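**Plan**
1. Retrosynthesis: the furan-2(5H)-one is removed first by cutting C3=C4 together with O1–C2. What remains, O1–C5–C4, is an α-ketol: the C5–OH sits beside a C4 ketone that already carries the exocyclic CH2O. C2–C3 is an unsubstituted two-carbon carbonyl unit, so one cumulated ylide (Ph3P=C=C=O) can put the whole ring on.
2. Further cuts: C4–CH2O (Weinreb amide plus alkoxymethyllithium); the =CH–CH2 bond between the two chain alkenes (B-alkyl Suzuki–Miyaura); the C5-CH2–CH= bond (alkenylmagnesium/Cu opening of methyl (R)-glycidate).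
3. Forward order: the cyclohexane ring is bought as β-cyclocitral and elaborated to an E-iodoalkene (7 steps). A dienyl α-hydroxy amide is made from propargyl alcohol (4 steps). Union and ketol formation follow, then closure of the butenolide as the last ring and last C–C bond, then deprotection.
4. Stereochemistry: the ring carbinol comes from Sharpless epoxidation, the ring CH from OH-directed hydrogenation, and C5 from the glycidate. The E-alkene comes from syn-carboalumination and the Z-alkene from chelated anti-carbomagnesiation. The geometry of the ring alkene is fixed by the ring.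

Key step: step 15

Remark: the hydroxy aldehyde of step 6 is drawn open-chain although it equilibrates with its lactol. The cyclohexylidene ester of step 4 is drawn as the Z-alkene expected from the reacting conformer, and this geometry is erased in step 5.

**Step 1**
Reactants: 1 β-cyclocitral (2,6,6-trimethylcyclohex-1-ene-1-carbaldehyde)
Product: 2 β-cyclogeraniol ((2,6,6-trimethylcyclohex-1-en-1-yl)methanol)
Conditions: NaBH4, MeOH, 0 °C
Reagents that add atoms: none
Why: Borohydride 1,2-reduction of the hindered enal gives the achiral allylic alcohol needed for the directed epoxidation.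

**Step 2**
Reactants: 2 β-cyclogeraniol
Product: 3 [(1S,6S)-2,2,6-trimethyl-7-oxabicyclo[4.1.0]heptan-1-yl]methanol
Conditions: Ti(OiPr)4 (10 mol %), L-(+)-diethyl tartrate (12 mol %), t-BuOOH, 4 Å MS, CH2Cl2, −20 °C
Reagents that add atoms: tert-butyl hydroperoxide CC(C)(C)OO
Why: In this Katsuki–Sharpless asymmetric epoxidation the Ti/L-(+)-tartrate complex binds the allylic OH and delivers oxygen to the same enantioface as in the geraniol to (2S,3S)-epoxygeraniol case, which sets the C–O centre that becomes the (S)-tertiary carbinol.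

**Step 3**
Reactants: 3 epoxy alcohol
Product: 5 ethyl (2E)-3-[(1R,6S)-2,2,6-trimethyl-7-oxabicyclo[4.1.0]heptan-1-yl]prop-2-enoate, via epoxy aldehyde 4 (not isolated)
Conditions: Dess–Martin periodinane, pyridine, CH2Cl2, 0 °C to rt; then Ph3P=CHCO2Et, 40 °C
Reagents that add atoms: (carbethoxymethylene)triphenylphosphorane CCOC(=O)C=P(c1ccccc1)(c1ccccc1)c1ccccc1
Why: Dess–Martin oxidation followed in the same flask by a Wittig reaction of the non-enolisable epoxy aldehyde with a stabilised ylide should give the E-enoate and leave the epoxide untouched.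

**Step 4**
Reactants: 5 epoxy enoate
Product: 6 ethyl 3-[(1Z,2S)-2-hydroxy-2,6,6-trimethylcyclohexylidene]propanoate
Conditions: SmI2 (2.5 equiv), THF–MeOH, −78 °C
Reagents that add atoms: none
Why: In the samarium diiodide reduction of a γ,δ-epoxy-α,β-unsaturated ester, electron transfer to the enoate expels the allylic C–O bond and kinetic α-protonation of the dienolate leaves the δ-hydroxy-β,γ-unsaturated ester, so the C–O bond at the methyl-bearing carbon keeps its configuration.

**Step 5**
Reactants: 6 hydroxy cyclohexylidene ester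
Product: 7 ethyl 3-[(1S,2S)-2-hydroxy-2,6,6-trimethylcyclohexyl]propanoate
Conditions: H2 (1–10 bar), [Ir(cod)(PCy3)(py)]PF6 (5 mol %), CH2Cl2, rt
Reagents that add atoms: none
Why: In this hydroxyl-directed hydrogenation with Crabtree's catalyst the tertiary OH binds iridium and both hydrogens arrive on the OH face, which places H cis and the side chain trans to OH at the new ring stereocentre (1S).

**Step 6**
Reactants: 7 hydroxy ester
Product: 9 (1S,2S)-2-(but-3-yn-1-yl)-1,3,3-trimethylcyclohexan-1-ol, via hydroxy aldehyde 8 (not isolated)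
Conditions: DIBAL-H (2.2 equiv), CH2Cl2, −78 °C; MeOH; then K2CO3, Ohira–Bestmann reagent, MeOH, 0 °C to rt
Reagents that add atoms: dimethyl (1-diazo-2-oxopropyl)phosphonate COP(=O)(OC)C(=[N+]=[N-])C(C)=O
Why: Partial DIBAL-H reduction of the ester and in-flask Seyferth–Gilbert homologation with the Ohira–Bestmann reagent turn the ester carbon into a terminal alkyne under mild base that tolerates the free tertiary alcohol.

**Step 7**
Reactants: 9 hydroxy alkyne
Product: 11 (1S,2S)-2-[(3E)-4-iodo-3-methylbut-3-en-1-yl]-1,3,3-trimethylcyclohexan-1-ol, via alkenylalane 10 (not isolated)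
Conditions: Me3Al (3.5 equiv), Cp2ZrCl2 (0.3 equiv), CH2Cl2, 0 °C to rt; then I2, THF, −30 °C
Reagents that add atoms: trimethylaluminium C[Al](C)C; iodine II
Why: Zirconium-catalysed methylalumination (Negishi carboalumination) adds Me and Al syn with Al on the terminal carbon, and iodinolysis with retention gives the E-iodoalkene while the OH is masked in the flask as its aluminium alkoxide.

**Step 8**
Reactants: 12 propargyl alcohol (prop-2-yn-1-ol)
Product: 14 (2Z)-2-(iodomethylidene)but-3-en-1-ol, via oxamagnesacycle 13 (not isolated)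
Conditions: CH2=CHMgBr (2.5 equiv), CuI (10 mol %), THF, −10 °C to rt; then I2, −40 to 0 °C
Reagents that add atoms: vinylmagnesium bromide C=C[Mg]Br; iodine II
Why: Copper-catalysed anti-carbomagnesiation of the propargylic alkoxide places the vinyl group on C2 and magnesium on C3 inside a five-membered oxamagnesacycle, so iodinolysis fixes iodine cis to CH2OH (Z).

**Step 9**
Reactants: 14 dienyl iodide alcohol
Product: 15 1-({[(2Z)-2-(iodomethylidene)but-3-en-1-yl]oxy}methyl)-4-methoxybenzene
Conditions: NaH, PMBCl, Bu4NI (cat.), THF–DMF, 0 °C to rt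
Reagents that add atoms: 4-methoxybenzyl chloride COc1ccc(CCl)cc1
Why: This is a Williamson etherification, and a PMB ether is chosen because a silyl ether cis to the later alkenyl-metal centre could migrate from O to C.

**Step 10**
Reactants: 15 PMB ether + 16 methyl (2R)-oxirane-2-carboxylate (methyl (R)-glycidate)
Product: 18 methyl (2R,4Z)-2-hydroxy-5-{[(4-methoxybenzyl)oxy]methyl}hepta-4,6-dienoate, via alkenylmagnesium chloride 17 (not isolated)
Conditions: iPrMgCl·LiCl, THF, 0 °C to rt; then CuI (15 mol %), 16, −40 to −20 °C; aq. NH4Cl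
Reagents that add atoms: none
Why: Iodine–magnesium exchange with retention of alkene geometry and copper-catalysed SN2 opening of the glycidic ester at its unsubstituted C3 give the α-hydroxy ester, and because the C2–O bond is not touched the (R)-centre of 16 becomes C5 of the target.

**Step 11**
Reactants: 18 α-hydroxy ester
Product: 19 (2R,4Z)-2-hydroxy-N-methoxy-5-{[(4-methoxybenzyl)oxy]methyl}-N-methylhepta-4,6-dienamide
Conditions: MeNH(OMe)·HCl, iPrMgCl, THF, −20 to 0 °C
Reagents that add atoms: N,O-dimethylhydroxylamine hydrochloride CNOC.Cl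
Why: Aminolysis of the methyl ester by the magnesium amide (Weinreb amide formation) runs on the magnesium alkoxide and does not touch the stereocentre.

**Step 12**
Reactants: 19 dienyl Weinreb amide + 11 E-iodoalkene
Product: 21 (2R,4Z,8E)-2-hydroxy-11-[(1S,2S)-2-hydroxy-2,6,6-trimethylcyclohexyl]-N-methoxy-5-{[(4-methoxybenzyl)oxy]methyl}-N,9-dimethylundeca-4,8-dienamide, via B-alkylborane 20 (not isolated)
Conditions: 9-BBN-H (2.3 equiv), THF, 0 °C to rt; then 11, Pd(dppf)Cl2 (5 mol %), AsPh3, Cs2CO3, DMF–H2O, rt
Reagents that add atoms: none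
Why: 9-BBN adds to the monosubstituted end of the 2-substituted 1,3-diene (as with myrcene-type dienes), and the primary B-alkylborane couples with the E-iodoalkene with retention in a B-alkyl Suzuki–Miyaura coupling that tolerates free OH groups.

**Step 13**
Reactants: 22 4-methoxybenzyl alcohol
Product: 23 tributyl({[(4-methoxyphenyl)methoxy]methyl})stannane
Conditions: NaH, THF–DMF, 0 °C; Bu3SnCH2I, rt
Reagents that add atoms: tributyl(iodomethyl)stannane CCCC[Sn](CCCC)(CCCC)CI
Why: Williamson alkylation of the alkoxide by the iodomethylstannane gives the precursor of an α-alkoxymethyl anion.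

**Step 14**
Reactants: 21 dihydroxy Weinreb amide + 23 stannane
Product: 25 (3R,5Z,9E)-3-hydroxy-12-[(1S,2S)-2-hydroxy-2,6,6-trimethylcyclohexyl]-1-[(4-methoxybenzyl)oxy]-6-{[(4-methoxybenzyl)oxy]methyl}-10-methyldodeca-5,9-dien-2-one, via alkoxymethyllithium 24 (not isolated)
Conditions: 23 (4 equiv), n-BuLi (3.8 equiv), THF, −78 °C; then 21, −78 to −50 °C; cold aq. NH4Cl
Reagents that add atoms: none
Why: Tin–lithium exchange gives the alkoxymethyllithium, which first deprotonates both OH groups and then adds only once to the Weinreb amide because the chelated tetrahedral adduct survives until the quench.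

**Step 15**
Reactants: 25 α-ketol
Product: 27 (5R)-5-[(2Z,6E)-9-[(1S,2S)-2-hydroxy-2,6,6-trimethylcyclohexyl]-3-{[(4-methoxybenzyl)oxy]methyl}-7-methylnona-2,6-dien-1-yl]-4-{[(4-methoxybenzyl)oxy]methyl}furan-2(5H)-one, via ester ylide 26 (not isolated)
Conditions: Ph3P=C=C=O (1.2 equiv), toluene (dilute), 80–110 °C
Reagents that add atoms: (triphenylphosphoranylidene)ketene (Bestmann ylide) O=C=C=P(c1ccccc1)(c1ccccc1)c1ccccc1
Why: The secondary C5–OH adds across the C=C of the cumulated ylide to give the ester-stabilised ylide 26, whose carbanionic C3 attacks the adjacent C4 ketone, and the bicyclic oxaphosphetane collapses with loss of Ph3P=O to leave the C3=C4 double bond, so O1–C2 and C3=C4 are both made and C2/C3 are brought in by one reagent under neutral conditions. The closest known reaction type is the addition/intramolecular Wittig synthesis of butenolides from α-hydroxy ketones (and of cardenolide rings from 21-hydroxy-20-ketones) with this ylide. The five-membered ring closes 5-exo-trig at the ketone carbon (enolendo with respect to the ylide ester), helped by the activating α-alkoxy group on the ketone and by the irreversible cycloreversion. No stereocentre is created: the ring forces C2 and C5 cis on the new alkene, and C5 should keep its (R)-configuration because none of its bonds is broken and no external base is present. The step needs chemoselectivity among four oxygen functions and three π-systems: both primary alcohols are PMB ethers, the tertiary ring OH is too hindered to add to the ylide, there is only one carbonyl group, and the two trisubstituted alkenes (the nearer of which would compete in a metathesis or carbene closure) are inert to a phosphorus ylide.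

**Step 16**
Reactants: 27 bis-PMB butenolide
Product: 28 (5R)-4-(hydroxymethyl)-5-[(2Z,6E)-9-[(1S,2S)-2-hydroxy-2,6,6-trimethylcyclohexyl]-3-(hydroxymethyl)-7-methylnona-2,6-dien-1-yl]furan-2(5H)-one (target)
Conditions: DDQ (3 equiv), CH2Cl2–pH 7 buffer, 0 °C
Reagents that add atoms: none
Why: Oxidative cleavage of both PMB ethers by DDQ (benzylic hydride abstraction, then hydrolysis of the oxocarbenium ion) is neutral and should leave the butenolide, the alkenes and the tertiary alcohol untouched.

**Compound list**
1 | β-cyclocitral | CC1=C(C=O)C(C)(C)CCC1 | starting material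
2 | β-cyclogeraniol | CC1=C(CO)C(C)(C)CCC1 | intermediate
3 | [(1S,6S)-2,2,6-trimethyl-7-oxabicyclo[4.1.0]heptan-1-yl]methanol | OC[C@]12O[C@@]1(C)CCCC2(C)C | intermediate
4 | (1R,6S)-2,2,6-trimethyl-7-oxabicyclo[4.1.0]heptane-1-carbaldehyde | O=C[C@]12O[C@@]1(C)CCCC2(C)C | intermediate
5 | ethyl (2E)-3-[(1R,6S)-2,2,6-trimethyl-7-oxabicyclo[4.1.0]heptan-1-yl]prop-2-enoate | CCOC(=O)/C=C/[C@]12O[C@@]1(C)CCCC2(C)C | intermediate
6 | ethyl 3-[(1Z,2S)-2-hydroxy-2,6,6-trimethylcyclohexylidene]propanoate | CCOC(=O)C/C=C1/C(C)(C)CCC[C@]1(C)O | intermediate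
7 | ethyl 3-[(1S,2S)-2-hydroxy-2,6,6-trimethylcyclohexyl]propanoate | CCOC(=O)CC[C@H]1C(C)(C)CCC[C@]1(C)O | intermediate
8 | 3-[(1S,2S)-2-hydroxy-2,6,6-trimethylcyclohexyl]propanal | O=CCC[C@H]1C(C)(C)CCC[C@]1(C)O | intermediate
9 | (1S,2S)-2-(but-3-yn-1-yl)-1,3,3-trimethylcyclohexan-1-ol | C#CCC[C@H]1C(C)(C)CCC[C@]1(C)O | intermediate
10 | dimethylaluminium alkoxide of (1S,2S)-2-[(3E)-4-(dimethylalumanyl)-3-methylbut-3-en-1-yl]-1,3,3-trimethylcyclohexan-1-ol | C/C(=C\[Al](C)C)CC[C@H]1C(C)(C)CCC[C@]1(C)O[Al](C)C | intermediate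
11 | (1S,2S)-2-[(3E)-4-iodo-3-methylbut-3-en-1-yl]-1,3,3-trimethylcyclohexan-1-ol | C/C(=C\I)CC[C@H]1C(C)(C)CCC[C@]1(C)O | intermediate
12 | propargyl alcohol | C#CCO | starting material
13 | 4-ethenyl-2,5-dihydro-1,2-oxamagnesole | C=CC1=C[Mg]OC1 | intermediate
14 | (2Z)-2-(iodomethylidene)but-3-en-1-ol | OC/C(C=C)=C\I | intermediate
15 | 1-({[(2Z)-2-(iodomethylidene)but-3-en-1-yl]oxy}methyl)-4-methoxybenzene | COc1ccc(COC/C(C=C)=C\I)cc1 | intermediate
16 | methyl (2R)-oxirane-2-carboxylate | COC(=O)[C@H]1CO1 | starting material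
17 | chloro[(1Z)-2-{[(4-methoxybenzyl)oxy]methyl}buta-1,3-dien-1-yl]magnesium | COc1ccc(COC/C(C=C)=C\[Mg]Cl)cc1 | intermediate
18 | methyl (2R,4Z)-2-hydroxy-5-{[(4-methoxybenzyl)oxy]methyl}hepta-4,6-dienoate | COC(=O)[C@H](O)C/C=C(/C=C)COCc1ccc(OC)cc1 | intermediate
19 | (2R,4Z)-2-hydroxy-N-methoxy-5-{[(4-methoxybenzyl)oxy]methyl}-N-methylhepta-4,6-dienamide | CON(C)C(=O)[C@H](O)C/C=C(/C=C)COCc1ccc(OC)cc1 | intermediate
20 | 7-(9-borabicyclo[3.3.1]nonan-9-yl) hept-4-enamide from 19, with its 2-OH as the 9-BBN borinate | CON(C)C(=O)[C@H](OB1C2CCCC1CCC2)C/C=C(/CCB1C2CCCC1CCC2)COCc1ccc(OC)cc1 | intermediate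
21 | (2R,4Z,8E)-2-hydroxy-11-[(1S,2S)-2-hydroxy-2,6,6-trimethylcyclohexyl]-N-methoxy-5-{[(4-methoxybenzyl)oxy]methyl}-N,9-dimethylundeca-4,8-dienamide | CON(C)C(=O)[C@H](O)C/C=C(/CC/C=C(\C)CC[C@H]1C(C)(C)CCC[C@]1(C)O)COCc1ccc(OC)cc1 | intermediate
22 | 4-methoxybenzyl alcohol | COc1ccc(CO)cc1 | starting material
23 | tributyl({[(4-methoxyphenyl)methoxy]methyl})stannane | CCCC[Sn](CCCC)(CCCC)COCc1ccc(OC)cc1 | intermediate
24 | {[(4-methoxybenzyl)oxy]methyl}lithium | [Li]COCc1ccc(OC)cc1 | intermediate
25 | (3R,5Z,9E)-3-hydroxy-12-[(1S,2S)-2-hydroxy-2,6,6-trimethylcyclohexyl]-1-[(4-methoxybenzyl)oxy]-6-{[(4-methoxybenzyl)oxy]methyl}-10-methyldodeca-5,9-dien-2-one | COc1ccc(COCC(=O)[C@H](O)C/C=C(/CC/C=C(\C)CC[C@H]2C(C)(C)CCC[C@]2(C)O)COCc2ccc(OC)cc2)cc1 | intermediate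
26 | (triphenylphosphoranylidene)acetate ester of 25 at the C3 hydroxyl | COc1ccc(COCC(=O)[C@H](OC(=O)C=P(c2ccccc2)(c2ccccc2)c2ccccc2)C/C=C(/CC/C=C(\C)CC[C@H]2C(C)(C)CCC[C@]2(C)O)COCc2ccc(OC)cc2)cc1 | intermediate
27 | (5R)-5-[(2Z,6E)-9-[(1S,2S)-2-hydroxy-2,6,6-trimethylcyclohexyl]-3-{[(4-methoxybenzyl)oxy]methyl}-7-methylnona-2,6-dien-1-yl]-4-{[(4-methoxybenzyl)oxy]methyl}furan-2(5H)-one | C/C(=C\CC/C(=C/C[C@H]1OC(=O)C=C1COCc1ccc(OC)cc1)COCc1ccc(OC)cc1)CC[C@H]1C(C)(C)CCC[C@]1(C)O | intermediate
28 | (5R)-4-(hydroxymethyl)-5-[(2Z,6E)-9-[(1S,2S)-2-hydroxy-2,6,6-trimethylcyclohexyl]-3-(hydroxymethyl)-7-methylnona-2,6-dien-1-yl]furan-2(5H)-one | C/C(=C\CC/C(=C/C[C@H]1OC(=O)C=C1CO)CO)CC[C@H]1C(C)(C)CCC[C@]1(C)O | target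

**Step count**
Total steps: 16.
Longest linear sequence: 11 steps (steps 1–7, 12, 14, 15, 16).

**Steps most likely to fail**

Step 15. The intramolecular Wittig reaction of the ester-stabilised ylide with a ketone flanked by two oxygenated carbons may be slow. At the temperature it needs, the ketol may enolise, so that configuration at C5 erodes or the ketol transposes. The fallback separates acylation from olefination and uses a more nucleophilic phosphonate carbanion in the cold. It sets out from 25. The C3 hydroxyl of 25 (C5 of the target) is esterified with diethylphosphonoacetic acid (EDC, DMAP, CH2Cl2, 0 °C) to the (diethoxyphosphoryl)acetate ester of 25 F1. This ester is closed by an intramolecular Horner–Wadsworth–Emmons reaction (LiCl, iPr2NEt, MeCN, 0 °C). The fallback comes back to the route at 27.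

Step 5. The exocyclic alkene lies between two fully substituted carbons and may not reach the iridium centre. The acidic iridium hydrides may also ionise the tertiary allylic alcohol. The fallback replaces coordination control by steric control in a temporary ring. It sets out from 6. Heating 6 with catalytic Ti(OiPr)4 in toluene, with removal of the alcohol formed, closes it to (8aS)-5,5,8a-trimethyl-3,5,6,7,8,8a-hexahydro-2H-chromen-2-one F2. In this bicycle the ring oxygen lies in the alkene plane, and the angular methyl group and one of the geminal methyl groups are axial on the same face. Heterogeneous hydrogenation (H2, Pd/C, EtOAc) should therefore add from the other face and give the trans-fused (4aS,8aS)-5,5,8a-trimethyloctahydro-2H-chromen-2-one F3. DIBAL-H reduction of F3 to the lactol and Ohira–Bestmann homologation, as in step 6, bring the fallback back to the route at 9.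

Step 12. The homoallylic B-alkylborane carries a borinate and a chelating amide and may transmetalate slowly under aqueous base. Protodeboronation, β-hydride elimination and base-induced erosion of the α-hydroxy amide centre could then compete. The fallback avoids boron-to-palladium transfer and base altogether. It sets out from 20. Oxidation with sodium perborate gives (2R,4Z)-2,7-dihydroxy-N-methoxy-5-{[(4-methoxybenzyl)oxy]methyl}-N-methylhept-4-enamide F4. The primary hydroxyl is converted selectively (I2, PPh3, imidazole, 0 °C) into (2R,4Z)-2-hydroxy-7-iodo-N-methoxy-5-{[(4-methoxybenzyl)oxy]methyl}-N-methylhept-4-enamide F5. F5 is joined to 11 by a nickel-catalysed reductive cross-electrophile coupling (NiI2, 4,4'-di-tert-butyl-2,2'-bipyridine, Mn, DMA), which tolerates free hydroxyl groups and retains the alkene geometry. The fallback comes back to the route at 21.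

**Further compounds**
F1 | step 15 | (diethoxyphosphoryl)acetate ester of 25 at the C3 hydroxyl | COc1ccc(COCC(=O)[C@H](OC(=O)CP(=O)(OCC)OCC)C/C=C(/CC/C=C(\C)CC[C@H]2C(C)(C)CCC[C@]2(C)O)COCc2ccc(OC)cc2)cc1
F2 | step 5 | (8aS)-5,5,8a-trimethyl-3,5,6,7,8,8a-hexahydro-2H-chromen-2-one | O=C1CC=C2C(C)(C)CCC[C@]2(C)O1
F3 | step 5 | (4aS,8aS)-5,5,8a-trimethyloctahydro-2H-chromen-2-one | O=C1CC[C@H]2C(C)(C)CCC[C@]2(C)O1
F4 | step 12 | (2R,4Z)-2,7-dihydroxy-N-methoxy-5-{[(4-methoxybenzyl)oxy]methyl}-N-methylhept-4-enamide | CON(C)C(=O)[C@H](O)C/C=C(/CCO)COCc1ccc(OC)cc1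
F5 | step 12 | (2R,4Z)-2-hydroxy-7-iodo-N-methoxy-5-{[(4-methoxybenzyl)oxy]methyl}-N-methylhept-4-enamide | CON(C)C(=O)[C@H](O)C/C=C(/CCI)COCc1ccc(OC)cc1
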